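The ether oxygen of the target bridges C5 and C10, the two carbons that would form the ring-fusion bond of a eudesmane decalin (ring A: C1–C5, C10; ring B: C5–C10). Everything therefore rests on inserting one oxygen into that C5–C10 bond: a Criegee rearrangement of a C5 perester converts both cyclohexane rings into the two oxepane rings of the 11-oxabicyclo[4.4.1]undecane in one operation, with C6, C7, C8 and C10 already fixed on the rigid decalin. The substrate is a trans-fused 5α-hydroperoxy-eudesma-4(15),11(13)-dien-6α,12-olide carrying 1β-OTES and 8β-OTBS, made by a Schenck ene reaction that also creates the C4 methylene.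

Key step: step 20

Remarks on the chemistry (each one line)
- Eudesmane/germacrane numbering (C1–C15) is used from compound 10 on; β means the face of the C10 methyl group; TBSO = tert-butyldimethylsilyloxy, TESO = triethylsilyloxy; the α/β labels of the decalin are kept after ring expansion.
- Protecting groups: C1 is unmasked before C8, so C1 carries the labile TES ether and C8 the robust TBS ether.
- C1 configuration: the C1 oxygen is placed β (equatorial), because an axial 1α-silyloxy group would be 1,3-diaxial to C5 on the face where singlet oxygen and the acylating agent must react; hydride reduction of the C1 ketone gives the β-alcohol directly.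
- C1 stays a silyl ether (not an ester) so that it withdraws as little electron density as possible from the migrating C10.
- Assumption: Rh/(R)-BINAP selects the enone face in step 2 as it does for cyclohex-2-enone; if the sense is opposite, the antipodal ligand is used.
- The C11 epimers formed in step 9 are carried together (11S drawn) and converge in step 18; either C7 epimer of 5 serves in step 4.

Step 1
Reactants: 1 4-methoxy-2-methylphenol
Product: 2 7-methyl-1,4-dioxaspiro[4.5]deca-6,9-dien-8-one
Conditions: PhI(OAc)2, ethylene glycol, MeCN, 0 °C to rt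
Reagents that add atoms: ethylene glycol, OCCO
Why: Oxidative dearomatisation of a para-alkoxyphenol by PhI(OAc)2 gives the quinone oxocarbenium ion, which the glycol captures and closes to the spiro-dioxolane with loss of methanol (quinone monoketal formation).

Step 2
Reactants: 2 7-methyl-1,4-dioxaspiro[4.5]deca-6,9-dien-8-one; 3 potassium isopropenyltrifluoroborate
Product: 4 (10R)-7-methyl-10-(prop-1-en-2-yl)-1,4-dioxaspiro[4.5]dec-6-en-8-one
Conditions: [Rh(cod)2]BF4 (cat.), (R)-BINAP, Et3N, toluene/H2O, 30 °C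
Reagents that add atoms: none
Why: Rhodium-catalysed asymmetric 1,4-addition of an alkenylboron reagent (Hayashi–Miyaura reaction) should occur only at the unsubstituted enone, the α-methyl enone being far less reactive, and the BINAP ligand selects the enone face, which sets the later C7.

Step 3
Reactants: 4 (10R)-7-methyl-10-(prop-1-en-2-yl)-1,4-dioxaspiro[4.5]dec-6-en-8-one
Product: 5 (7R,10R)-7-methyl-10-(prop-1-en-2-yl)-1,4-dioxaspiro[4.5]decan-8-one
Conditions: H2 (35 bar), [(Ph3P)CuH]6 (cat.), t-BuOH, THF, rt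
Reagents that add atoms: none
Why: Copper hydride catalysed conjugate reduction saturates the remaining enone and leaves the isolated isopropenyl group and the ketal untouched; the configuration of the methyl-bearing carbon does not matter because it is enolised in step 4.

Step 4
Reactants: 5 (7R,10R)-7-methyl-10-(prop-1-en-2-yl)-1,4-dioxaspiro[4.5]decan-8-one; 6 ethyl vinyl ketone
Product: 9 (7R,10R)-7-methyl-7-(3-oxopentyl)-10-(prop-1-en-2-yl)-1,4-dioxaspiro[4.5]decan-8-one, via ketimine 7 (not isolated), via Michael adduct ketimine 8 (not isolated)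
Conditions: (R)-1-phenylethylamine, TsOH (cat.), toluene, reflux (−H2O); then 6, THF, 40 °C; then AcOH/NaOAc (aq.), rt
Reagents that add atoms: water, O
Why: Deracemising Michael addition of a chiral ketimine: the more substituted secondary enamine tautomer of 7 adds to the enone through a cyclic aza-ene-like transition state on the face away from the phenyl group, creating the quaternary carbon (later C10, methyl β) under control of the amine, and buffered hydrolysis releases the 1,5-diketone.

Step 5
Reactants: 9 (7R,10R)-7-methyl-7-(3-oxopentyl)-10-(prop-1-en-2-yl)-1,4-dioxaspiro[4.5]decan-8-one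
Product: 10 8,8-ethylenedioxyeudesma-4,11-dien-3-one
Conditions: NaOMe, MeOH, rt to 50 °C
Reagents that add atoms: none
Why: Intramolecular aldol condensation of the 1,5-diketone (second stage of a Robinson annulation) closes ring A as the 4-methyl-Δ4-3-ketone without touching C7 or C10.

Step 6
Reactants: 10 8,8-ethylenedioxyeudesma-4,11-dien-3-one
Product: 11 eudesma-4,11-diene-3,8-dione
Conditions: PPTS, acetone/H2O, 55 °C
Reagents that add atoms: water, O
Why: Acid-catalysed hydrolysis of the dioxolane under weakly acidic conditions frees the C8 ketone while keeping the β,γ-isopropenyl group out of conjugation.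

Step 7
Reactants: 11 eudesma-4,11-diene-3,8-dione
Product: 12 8β-hydroxyeudesma-4,11-dien-3-one
Conditions: NaBH4 (0.3 equiv), EtOH, −20 °C
Reagents that add atoms: none
Why: Chemoselective borohydride reduction of the saturated ketone beside the less electrophilic enone; hydride should enter from the α face because the axial trajectory on the β face is blocked by the 1,3-diaxial C10 methyl, giving the axial 8β-alcohol.

Step 8
Reactants: 12 8β-hydroxyeudesma-4,11-dien-3-one
Product: 13 8β-TBSO-eudesma-4,11-dien-3-one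
Conditions: TBSOTf, 2,6-lutidine, CH2Cl2, −40 to 0 °C
Reagents that add atoms: tert-butyldimethylsilyl trifluoromethanesulfonate, CC(C)(C)[Si](C)(C)OS(=O)(=O)C(F)(F)F
Why: Silylation of the hindered axial alcohol with a silyl triflate (standard protection) installs the robust group that must last until step 25.

Step 9
Reactants: 13 8β-TBSO-eudesma-4,11-dien-3-one
Product: 15 12-hydroxy-8β-TBSO-eudesm-4-en-3-one, via pinacol boronate 14 (not isolated)
Conditions: HBpin, [Ir(cod)Cl]2 (cat.), dppe, CH2Cl2, rt; then H2O2, NaOH (aq.), THF, 0 °C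
Reagents that add atoms: hydrogen peroxide, OO
Why: Iridium-catalysed anti-Markovnikov hydroboration with pinacolborane is selective for the 1,1-disubstituted alkene and does not reduce the enone, and oxidation of the C–B bond gives the primary C12 alcohol; the new C11 centre is of no consequence.

Step 10
Reactants: 15 12-hydroxy-8β-TBSO-eudesm-4-en-3-one
Product: 17 6α,12-dihydroxy-8β-TBSO-eudesm-4-en-3-one, via dienol silyl ether 16 (not isolated)
Conditions: TMSOTf, Et3N, CH2Cl2, 0 °C; then mCPBA, NaHCO3, −20 °C; then 1 M HCl, THF, 0 °C to rt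
Reagents that add atoms: 3-chloroperbenzoic acid, OOC(=O)c1cccc(Cl)c1
Why: Vinylogous Rubottom oxidation: the thermodynamic 3,5-dienol silyl ether is epoxidised at C5=C6 from the α face, the β face being screened by the syn-axial 8β-silyloxy and C10 methyl groups, and the acidic work-up removes the trimethylsilyl groups and lets any 6β epimer equilibrate through the dienol to the equatorial 6α-alcohol.

Step 11
Reactants: 17 6α,12-dihydroxy-8β-TBSO-eudesm-4-en-3-one
Product: 18 3-oxo-8β-TBSO-eudesm-4-en-6α,12-olide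
Conditions: TEMPO (cat.), PhI(OAc)2, CH2Cl2, rt
Reagents that add atoms: none
Why: Oxoammonium (TEMPO) oxidation is selective for the primary alcohol, and the aldehyde is trapped by the 6α-hydroxyl as a lactol that is oxidised on to the γ-lactone (oxidative lactonisation), so C6 keeps its configuration and the lactone is trans-fused.

Step 12
Reactants: 18 3-oxo-8β-TBSO-eudesm-4-en-6α,12-olide
Product: 19 3-oxo-8β-TBSO-eudesma-1,4-dien-6α,12-olide
Conditions: DDQ, dioxane, reflux
Reagents that add atoms: none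
Why: Dehydrogenation of a Δ4-3-ketone with DDQ under neutral conditions proceeds through the C2 enol to the cross-conjugated 1,4-dien-3-one, the C6 oxygen precluding the alternative 4,6-dienone.

Step 13
Reactants: 19 3-oxo-8β-TBSO-eudesma-1,4-dien-6α,12-olide
Product: 20 1α,2α-epoxy-3-oxo-8β-TBSO-eudesm-4-en-6α,12-olide
Conditions: t-BuOOH, DBU, CH2Cl2, 0 °C to rt
Reagents that add atoms: tert-butyl hydroperoxide, CC(C)(C)OO
Why: Nucleophilic (Weitz–Scheffer) epoxidation attacks the less substituted C1=C2 bond of the cross-conjugated dienone from the α face, opposite the C10 methyl group, and the non-aqueous base spares the lactone.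

Step 14
Reactants: 20 1α,2α-epoxy-3-oxo-8β-TBSO-eudesm-4-en-6α,12-olide
Product: 22 1α-hydroxy-8β-TBSO-eudesma-2,4-dien-6α,12-olide, via epoxy hydrazone 21 (not isolated)
Conditions: N2H4·H2O, AcOH (cat.), MeOH, 0 °C to rt
Reagents that add atoms: none
Why: Wharton transposition: the hydrazone of the epoxy ketone opens the epoxide and loses N2 to give the allylic alcohol, so that oxygen arrives at C1 and C3 is deoxygenated in one operation.

Step 15
Reactants: 22 1α-hydroxy-8β-TBSO-eudesma-2,4-dien-6α,12-olide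
Product: 23 1-oxo-8β-TBSO-eudesma-2,4-dien-6α,12-olide
Conditions: Dess–Martin periodinane, NaHCO3, CH2Cl2, 0 °C to rt
Reagents that add atoms: none
Why: Dess–Martin oxidation of the allylic alcohol under buffered conditions gives the linear dienone and erases the C1 centre that was set on the unwanted face.

Step 16
Reactants: 23 1-oxo-8β-TBSO-eudesma-2,4-dien-6α,12-olide
Product: 25 1β-hydroxy-8β-TBSO-eudesm-4-en-6α,12-olide, via saturated ketone 24 (not isolated)
Conditions: Li(s-Bu)3BH, THF, −78 °C; then MeOH, NaBH4, −78 to 0 °C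
Reagents that add atoms: none
Why: Conjugate hydride reduction of the enone, favoured because the carbonyl is shielded by the adjacent quaternary C10 and C3 carries no extra substituent, gives the C1 ketone after protonation, and borohydride then attacks C1 from the α face, anti to the C10 methyl, to give the equatorial 1β-alcohol.

Step 17
Reactants: 25 1β-hydroxy-8β-TBSO-eudesm-4-en-6α,12-olide
Product: 26 1β-TESO-8β-TBSO-eudesm-4-en-6α,12-olide
Conditions: TESOTf, 2,6-lutidine, CH2Cl2, −40 °C
Reagents that add atoms: triethylsilyl trifluoromethanesulfonate, CC[Si](CC)(CC)OS(=O)(=O)C(F)(F)F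
Why: Silylation with the triethylsilyl triflate gives a C1 ether that is more labile than the C8 TBS ether, as the order of unmasking in steps 22 and 25 requires.

Step 18
Reactants: 26 1β-TESO-8β-TBSO-eudesm-4-en-6α,12-olide
Product: 28 1β-TESO-8β-TBSO-eudesma-4,11(13)-dien-6α,12-olide, via selenide 27 (not isolated)
Conditions: LiN(i-Pr)2, THF, −78 °C; PhSeCl; then NaIO4, NaHCO3, THF/MeOH/H2O, rt
Reagents that add atoms: none
Why: α-Selenenylation of the lactone enolate followed by oxidation to the selenoxide and syn-elimination, which in trans-fused α-methyl lactones runs toward the methyl group and so gives the exocyclic methylene and removes the C11 centre.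

Step 19
Reactants: 28 1β-TESO-8β-TBSO-eudesma-4,11(13)-dien-6α,12-olide
Product: 29 5α-hydroperoxy-1β-TESO-8β-TBSO-eudesma-4(15),11(13)-dien-6α,12-olide
Conditions: O2, visible light, tetraphenylporphyrin (cat.), CH2Cl2, −20 °C
Reagents that add atoms: dioxygen, O=O
Why: Schenck ene reaction: singlet oxygen should attack the tetrasubstituted C4=C5 bond on the α face (the β face carries the C10 methyl and both silyloxy groups), bond to C5 and abstract a hydrogen from C15, giving the trans-fused 5α-hydroperoxide and the C4 methylene; H6 lies on the β face and the electron-poor lactone methylene is inert.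

Step 20
Reactants: 29 5α-hydroperoxy-1β-TESO-8β-TBSO-eudesma-4(15),11(13)-dien-6α,12-olide
Product: 31 5β-acetoxy-5α,10α-epoxy-1β-TESO-8β-TBSO-germacra-4(15),11(13)-dien-6α,12-olide, via peracetate 30 (not isolated)
Conditions: Ac2O, pyridine, DMAP (cat.), CH2Cl2, 0 to 40 °C
Reagents that add atoms: acetic anhydride, CC(=O)OC(C)=O
Why: Acetylation of the tertiary hydroperoxide gives the peracetate, whose O–O bond ionises with a concerted suprafacial 1,2-shift of C10 from C5 to the proximal oxygen (retention at C10), and the bridgehead oxocarbenium–acetate ion pair collapses at C5. The closest known reaction is the Criegee rearrangement of trans-9-decalyl peresters to 1,6-epoxycyclodecyl esters. Both oxepane rings (C10–O–C5–C4–C3–C2–C1 and C10–O–C5–C6–C7–C8–C9) are closed by this single insertion of oxygen into the shared C5–C10 bond, a ring expansion by 1,2-migration and not an end-to-end cyclisation. The new stereocentre C5 is fixed by the bicyclo[4.4.1] framework, since acetate can only occupy the one open position of the bridgehead carbon. The step needs C10 to migrate in preference to C4 and C6: C10 is a tertiary alkyl carbon whose bond to C5 can lie antiperiplanar to the O–O bond of the axial 5α-perester, C4 is an sp2 carbon, C6 is deactivated by the lactone acyloxy group, and the C1 oxygen is an equatorial silyl ether.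

Step 21
Reactants: 31 5β-acetoxy-5α,10α-epoxy-1β-TESO-8β-TBSO-germacra-4(15),11(13)-dien-6α,12-olide
Product: 32 5α,10α-epoxy-1β-TESO-8β-TBSO-germacra-4(15),11(13)-dien-6α,12-olide
Conditions: Et3SiH, BF3·OEt2, CH2Cl2, −78 to −30 °C
Reagents that add atoms: none
Why: Ionic hydrogenation of a ketal acetate: BF3 ionises the acetate to the bridgehead oxocarbenium ion and Et3SiH delivers hydride to its only accessible position, so C5–H has the configuration dictated by the bicycle.

Step 22
Reactants: 32 5α,10α-epoxy-1β-TESO-8β-TBSO-germacra-4(15),11(13)-dien-6α,12-olide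
Product: 33 5α,10α-epoxy-1β-hydroxy-8β-TBSO-germacra-4(15),11(13)-dien-6α,12-olide
Conditions: PPTS, MeOH, 0 °C to rt
Reagents that add atoms: none
Why: Acid-catalysed methanolysis cleaves the triethylsilyl ether much faster than the hindered TBS ether (selective desilylation).

Step 23
Reactants: 33 5α,10α-epoxy-1β-hydroxy-8β-TBSO-germacra-4(15),11(13)-dien-6α,12-olide
Product: 34 5α,10α-epoxy-1-oxo-8β-TBSO-germacra-4(15),11(13)-dien-6α,12-olide
Conditions: Dess–Martin periodinane, NaHCO3, CH2Cl2, rt
Reagents that add atoms: none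
Why: Dess–Martin oxidation of the secondary alcohol gives the C1 ketone under neutral conditions that the α-methylene lactone tolerates.

Step 24
Reactants: 34 5α,10α-epoxy-1-oxo-8β-TBSO-germacra-4(15),11(13)-dien-6α,12-olide
Product: 36 5α,10α-epoxy-1-oxo-8β-TBSO-germacra-2,4(15),11(13)-trien-6α,12-olide, via silyl enol ether 35 (not isolated)
Conditions: TMSOTf, Et3N, CH2Cl2, 0 °C; then Pd(OAc)2, MeCN, rt
Reagents that add atoms: none
Why: Saegusa–Ito oxidation: soft enolisation can only occur toward C2 because C10 is quaternary, and Pd(OAc)2 converts the silyl enol ether to the enone conjugated with the C4 methylene.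

Step 25
Reactants: 36 5α,10α-epoxy-1-oxo-8β-TBSO-germacra-2,4(15),11(13)-trien-6α,12-olide
Product: 37 5α,10α-epoxy-8β-hydroxy-1-oxogermacra-2,4(15),11(13)-trien-6α,12-olide
Conditions: HF·pyridine, pyridine, THF, 0 °C to rt
Reagents that add atoms: none
Why: Fluoride cleavage of the secondary TBS ether under acidic buffered conditions avoids base, which could add to the Michael acceptors or move the lactone to the C8 oxygen.

Step 26
Reactants: 37 5α,10α-epoxy-8β-hydroxy-1-oxogermacra-2,4(15),11(13)-trien-6α,12-olide; 38 angelic acid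
Product: 40 8β-angeloyloxy-5α,10α-epoxy-1-oxogermacra-2,4(15),11(13)-trien-6α,12-olide (CNP0282559.1), via mixed anhydride 39 (not isolated)
Conditions: 38, 2,4,6-trichlorobenzoyl chloride, Et3N, toluene, rt; then 37, 80 °C
Reagents that add atoms: none
Why: Yamaguchi esterification: the mixed anhydride of angelic acid acylates the hindered alcohol at its less hindered carbonyl without passing through an acid chloride or ketene, which should keep the Z geometry of the angelate.

Compound list
1 | 4-methoxy-2-methylphenol | Cc1cc(OC)ccc1O | starting material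
2 | 7-methyl-1,4-dioxaspiro[4.5]deca-6,9-dien-8-one | CC1=CC2(OCCO2)C=CC1=O | intermediate
3 | potassium isopropenyltrifluoroborate | [K+].C=C(C)[B-](F)(F)F | starting material
4 | (10R)-7-methyl-10-(prop-1-en-2-yl)-1,4-dioxaspiro[4.5]dec-6-en-8-one | CC1=CC2(OCCO2)[C@@H](C(C)=C)CC1=O | intermediate
5 | (7R,10R)-7-methyl-10-(prop-1-en-2-yl)-1,4-dioxaspiro[4.5]decan-8-one | C[C@@H]1CC2(OCCO2)[C@@H](C(C)=C)CC1=O | intermediate
6 | ethyl vinyl ketone | CCC(=O)C=C | starting material
7 | N-[(R)-1-phenylethyl] ketimine of 5 | C[C@@H]1CC2(OCCO2)[C@@H](C(C)=C)CC1=N[C@H](C)c1ccccc1 | intermediate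
8 | N-[(R)-1-phenylethyl] ketimine of 9 | CCC(=O)CC[C@]1(C)CC2(OCCO2)[C@@H](C(C)=C)CC1=N[C@H](C)c1ccccc1 | intermediate
9 | (7R,10R)-7-methyl-7-(3-oxopentyl)-10-(prop-1-en-2-yl)-1,4-dioxaspiro[4.5]decan-8-one | CCC(=O)CC[C@]1(C)CC2(OCCO2)[C@@H](C(C)=C)CC1=O | intermediate
10 | 8,8-ethylenedioxyeudesma-4,11-dien-3-one (10β-methyl, 7β-isopropenyl) | CC1=C2C[C@H](C(C)=C)C3(OCCO3)C[C@@]2(C)CCC1=O | intermediate
11 | eudesma-4,11-diene-3,8-dione | CC1=C2C[C@H](C(C)=C)C(=O)C[C@@]2(C)CCC1=O | intermediate
12 | 8β-hydroxyeudesma-4,11-dien-3-one | CC1=C2C[C@H](C(C)=C)[C@H](O)C[C@@]2(C)CCC1=O | intermediate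
13 | 8β-TBSO-eudesma-4,11-dien-3-one | CC1=C2C[C@H](C(C)=C)[C@H](O[Si](C)(C)C(C)(C)C)C[C@@]2(C)CCC1=O | intermediate
14 | 12-(pinacolatoboryl)-8β-TBSO-eudesm-4-en-3-one (11R drawn) | CC1=C2C[C@H]([C@H](C)CB3OC(C)(C)C(C)(C)O3)[C@H](O[Si](C)(C)C(C)(C)C)C[C@@]2(C)CCC1=O | intermediate
15 | 12-hydroxy-8β-TBSO-eudesm-4-en-3-one (11S drawn) | CC1=C2C[C@H]([C@H](C)CO)[C@H](O[Si](C)(C)C(C)(C)C)C[C@@]2(C)CCC1=O | intermediate
16 | 3,12-bis(trimethylsilyloxy)-8β-TBSO-eudesma-3,5-diene | CC1=C(O[Si](C)(C)C)CC[C@]2(C)C[C@@H](O[Si](C)(C)C(C)(C)C)[C@@H]([C@H](C)CO[Si](C)(C)C)C=C12 | intermediate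
17 | 6α,12-dihydroxy-8β-TBSO-eudesm-4-en-3-one | CC1=C2[C@@H](O)[C@H]([C@H](C)CO)[C@H](O[Si](C)(C)C(C)(C)C)C[C@@]2(C)CCC1=O | intermediate
18 | 3-oxo-8β-TBSO-eudesm-4-en-6α,12-olide (11S) | C[C@H]1[C@@H]2[C@H](O[Si](C)(C)C(C)(C)C)C[C@]3(CCC(=O)C(=C3[C@H]2OC1=O)C)C | intermediate
19 | 3-oxo-8β-TBSO-eudesma-1,4-dien-6α,12-olide | C[C@H]1[C@@H]2[C@H](O[Si](C)(C)C(C)(C)C)C[C@]3(C=CC(=O)C(=C3[C@H]2OC1=O)C)C | intermediate
20 | 1α,2α-epoxy-3-oxo-8β-TBSO-eudesm-4-en-6α,12-olide | C[C@H]1[C@@H]2[C@H](O[Si](C)(C)C(C)(C)C)C[C@]3([C@H]4O[C@H]4C(=O)C(=C3[C@H]2OC1=O)C)C | intermediate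
21 | C3 hydrazone of 20 | C[C@H]1[C@@H]2[C@H](O[Si](C)(C)C(C)(C)C)C[C@]3([C@H]4O[C@H]4C(=NN)C(=C3[C@H]2OC1=O)C)C | intermediate
22 | 1α-hydroxy-8β-TBSO-eudesma-2,4-dien-6α,12-olide | C[C@H]1[C@@H]2[C@H](O[Si](C)(C)C(C)(C)C)C[C@]3([C@@H](O)C=CC(=C3[C@H]2OC1=O)C)C | intermediate
23 | 1-oxo-8β-TBSO-eudesma-2,4-dien-6α,12-olide | C[C@H]1[C@@H]2[C@H](O[Si](C)(C)C(C)(C)C)C[C@]3(C(=O)C=CC(=C3[C@H]2OC1=O)C)C | intermediate
24 | 1-oxo-8β-TBSO-eudesm-4-en-6α,12-olide | C[C@H]1[C@@H]2[C@H](O[Si](C)(C)C(C)(C)C)C[C@]3(C(=O)CCC(=C3[C@H]2OC1=O)C)C | intermediate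
25 | 1β-hydroxy-8β-TBSO-eudesm-4-en-6α,12-olide | C[C@H]1[C@@H]2[C@H](O[Si](C)(C)C(C)(C)C)C[C@]3([C@H](O)CCC(=C3[C@H]2OC1=O)C)C | intermediate
26 | 1β-TESO-8β-TBSO-eudesm-4-en-6α,12-olide | C[C@H]1[C@@H]2[C@H](O[Si](C)(C)C(C)(C)C)C[C@]3([C@H](O[Si](CC)(CC)CC)CCC(=C3[C@H]2OC1=O)C)C | intermediate
27 | 11α-phenylselanyl derivative of 26 | C[C@]1([Se]c4ccccc4)[C@@H]2[C@H](O[Si](C)(C)C(C)(C)C)C[C@]3([C@H](O[Si](CC)(CC)CC)CCC(=C3[C@H]2OC1=O)C)C | intermediate
28 | 1β-TESO-8β-TBSO-eudesma-4,11(13)-dien-6α,12-olide | C=C1[C@@H]2[C@H](O[Si](C)(C)C(C)(C)C)C[C@]3([C@H](O[Si](CC)(CC)CC)CCC(=C3[C@H]2OC1=O)C)C | intermediate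
29 | 5α-hydroperoxy-1β-TESO-8β-TBSO-eudesma-4(15),11(13)-dien-6α,12-olide | C=C1C(=O)O[C@H]2[C@H]1[C@H](O[Si](C)(C)C(C)(C)C)C[C@]1(C)[C@]2(OO)C(=C)CC[C@H]1O[Si](CC)(CC)CC | intermediate
30 | 5α-acetylperoxy analogue of 29 | C=C1C(=O)O[C@H]2[C@H]1[C@H](O[Si](C)(C)C(C)(C)C)C[C@]1(C)[C@]2(OOC(C)=O)C(=C)CC[C@H]1O[Si](CC)(CC)CC | intermediate
31 | 5β-acetoxy-5α,10α-epoxy-1β-TESO-8β-TBSO-germacra-4(15),11(13)-dien-6α,12-olide | C=C1C(=O)O[C@H]2[C@H]1[C@H](O[Si](C)(C)C(C)(C)C)C[C@]1(C)O[C@@]2(OC(C)=O)C(=C)CC[C@H]1O[Si](CC)(CC)CC | intermediate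
32 | 5α,10α-epoxy-1β-TESO-8β-TBSO-germacra-4(15),11(13)-dien-6α,12-olide | C=C1C(=O)O[C@H]2[C@H]1[C@H](O[Si](C)(C)C(C)(C)C)C[C@]1(C)O[C@H]2C(=C)CC[C@H]1O[Si](CC)(CC)CC | intermediate
33 | 5α,10α-epoxy-1β-hydroxy-8β-TBSO-germacra-4(15),11(13)-dien-6α,12-olide | C=C1C(=O)O[C@H]2[C@H]1[C@H](O[Si](C)(C)C(C)(C)C)C[C@]1(C)O[C@H]2C(=C)CC[C@H]1O | intermediate
34 | 5α,10α-epoxy-1-oxo-8β-TBSO-germacra-4(15),11(13)-dien-6α,12-olide | C=C1C(=O)O[C@H]2[C@H]1[C@H](O[Si](C)(C)C(C)(C)C)C[C@]1(C)O[C@H]2C(=C)CCC1=O | intermediate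
35 | 1-trimethylsilyloxy-1-ene (silyl enol ether) of 34 | C=C1C(=O)O[C@H]2[C@H]1[C@H](O[Si](C)(C)C(C)(C)C)C[C@]1(C)O[C@H]2C(=C)CC=C1O[Si](C)(C)C | intermediate
36 | 5α,10α-epoxy-1-oxo-8β-TBSO-germacra-2,4(15),11(13)-trien-6α,12-olide | C=C1C(=O)O[C@H]2[C@H]1[C@H](O[Si](C)(C)C(C)(C)C)C[C@]1(C)O[C@H]2C(=C)C=CC1=O | intermediate
37 | 5α,10α-epoxy-8β-hydroxy-1-oxogermacra-2,4(15),11(13)-trien-6α,12-olide | C=C1C(=O)O[C@H]2[C@H]1[C@H](O)C[C@]1(C)O[C@H]2C(=C)C=CC1=O | intermediate
38 | angelic acid | C/C=C(/C)C(=O)O | starting material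
39 | angelic 2,4,6-trichlorobenzoic anhydride | C/C=C(/C)C(=O)OC(=O)c1c(Cl)cc(Cl)cc1Cl | intermediate
40 | 8β-angeloyloxy-5α,10α-epoxy-1-oxogermacra-2,4(15),11(13)-trien-6α,12-olide (CNP0282559.1) | C=C1C(=O)O[C@H]2[C@H]1[C@H](OC(=O)/C(C)=C\C)C[C@]1(C)O[C@H]2C(=C)C=CC1=O | target

Total step count: 26. Longest linear sequence: 26 steps (1 to 40).

Steps most likely to fail

Step 20. The perester may ionise with migration of the vinylic C4 (a Hock-type cleavage of ring A), or the allylic peroxide may transpose, instead of C10 migrating. The fallback replaces the cationic shift by a radical cleavage of the same bond. It sets out from hydroperoxide 29, whose O–O bond is reduced with PPh3 to the tertiary allylic alcohol F1. Irradiation of F1 with PhI(OAc)2 and I2 in CH2Cl2 should generate the C5 alkoxy radical, which fragments the C5–C10 bond toward the tertiary C10 radical. Oxidation of that radical to the cation, transannular capture by the new C5 carbonyl oxygen and addition of acetate should bring the route back to ketal acetate 31.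

Step 21. The bridgehead acetate, flanked by the electron-poor C6 carbon, may fail to ionise, or hydride may enter at C15 with allylic shift. The fallback avoids the isolated acetate. It sets out from hydroperoxide 29, which is treated with (CF3CO)2O and 2,6-di-tert-butylpyridine in CH2Cl2 at −78 °C. The pertrifluoroacetate F2 should rearrange at low temperature to the far more labile bridgehead trifluoroacetate F3. Et3SiH and TMSOTf are added to the same flask so that the ion pair is reduced as it forms, and the route is rejoined at ether 32.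

Step 26. Slow acylation of the hindered axial 8β-hydroxyl may allow the angeloyl unit to isomerise from Z to E before it is transferred. The fallback masks the double bond. Anti addition of Br2 to angelic acid 38 gives dibromo acid F4 (either enantiomer serves). Steglich esterification of alcohol 37 with F4 (DCC, DMAP, CH2Cl2) gives dibromo ester F5. Anti debromination with NaI in acetone should regenerate the Z alkene stereospecifically and arrive at target 40.

Further compounds
F1 | step 20 | 5α-hydroxy-1β-TESO-8β-TBSO-eudesma-4(15),11(13)-dien-6α,12-olide | C=C1C(=O)O[C@H]2[C@H]1[C@H](O[Si](C)(C)C(C)(C)C)C[C@]1(C)[C@]2(O)C(=C)CC[C@H]1O[Si](CC)(CC)CC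
F2 | step 21 | 5α-trifluoroacetylperoxy analogue of 29 | C=C1C(=O)O[C@H]2[C@H]1[C@H](O[Si](C)(C)C(C)(C)C)C[C@]1(C)[C@]2(OOC(=O)C(F)(F)F)C(=C)CC[C@H]1O[Si](CC)(CC)CC
F3 | step 21 | 5β-trifluoroacetoxy-5α,10α-epoxy-1β-TESO-8β-TBSO-germacra-4(15),11(13)-dien-6α,12-olide | C=C1C(=O)O[C@H]2[C@H]1[C@H](O[Si](C)(C)C(C)(C)C)C[C@]1(C)O[C@@]2(OC(=O)C(F)(F)F)C(=C)CC[C@H]1O[Si](CC)(CC)CC
F4 | step 26 | (2S,3S)-2,3-dibromo-2-methylbutanoic acid | C[C@H](Br)[C@@](C)(Br)C(=O)O
F5 | step 26 | 8β-(2,3-dibromo-2-methylbutanoyloxy) analogue of 40 | C=C1C(=O)O[C@H]2[C@H]1[C@H](OC(=O)[C@](C)(Br)[C@H](C)Br)C[C@]1(C)O[C@H]2C(=C)C=CC1=O
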